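The bond cut is that between C1, the methine that carries the pendant 3,4-dimethoxyphenyl group, and C8a of the dimethoxybenzene ring A. C8a stands para to the C6 methoxy group and is the innately nucleophilic ring carbon. An intramolecular Friedel–Crafts acylation of (2R,3R)-4-(3,4-dimethoxyphenyl)-2,3-dimethylbutanoic acid therefore closes the carbocycle as a 1-tetralone, with C1 arriving at the ketone level. The cis-dimethyl C1–C4 chain of that acid maps onto meso-2,3-dimethylsuccinic anhydride, which is desymmetrised catalytically. Aryl addition and dehydration then give the C1=C2 alkene, and hydrogenation anti to the C3 methyl group sets C1 and C2 all-cis.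

Key step: step 4

Remark on numbering: tetralin numbering of the target is used throughout (C1 aryl-bearing methine, C2 and C3 methyl-bearing, C4 methylene, C4a and C8a ring-fusion carbons, ring A the fused dimethoxybenzene ring). The target is the all-cis (1S,2R,3R) isomer.

Assumption: which antipode of the phosphoramidite ligand gives the (2R,3S) keto acid in step 2 is assigned in the first run, and that antipode is then used.

Step 1
Reactants: 1 meso-2,3-dimethylsuccinic acid
Product: 2 meso-2,3-dimethylsuccinic anhydride (cis-3,4-dimethyloxolane-2,5-dione)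
Conditions: AcCl, reflux; evaporate
Reagents that add atoms: none
Why: Acetyl chloride acylates one carboxyl group to a mixed anhydride that closes to the five-membered cyclic anhydride (cyclodehydration of a 1,4-diacid), and since neither methine is touched the meso, cis-dimethyl configuration is kept.

Step 2
Reactants: 2 meso-2,3-dimethylsuccinic anhydride; 3 4-bromo-1,2-dimethoxybenzene
Product: 6 (2R,3S)-4-(3,4-dimethoxyphenyl)-2,3-dimethyl-4-oxobutanoic acid, via aryllithium 4 (not isolated), via arylzinc triflate 5 (not isolated)
Conditions: 3, n-BuLi, THF, −78 °C; Zn(OTf)2, −78 °C to rt; then 2, [Rh(cod)Cl]2 (4 mol %), TADDOL-derived N,N-dimethylphosphoramidite (8 mol %), DMF, 50 °C; aq. HCl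
Reagents that add atoms: none
Why: Enantioselective desymmetrisation of a meso cyclic anhydride by rhodium-catalysed acyl cross-coupling with an arylzinc reagent: the chiral rhodium complex inserts into one of the two enantiotopic acyl–oxygen bonds (the one next to the (S)-configured carbon), the aryl group is transferred from zinc and reductive elimination gives the aryl ketone, so the ligand fixes the carbon that becomes C3 of the target while both methines keep their cis relation.

Step 3
Reactants: 6 (2R,3S)-4-(3,4-dimethoxyphenyl)-2,3-dimethyl-4-oxobutanoic acid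
Product: 9 (2R,3R)-4-(3,4-dimethoxyphenyl)-2,3-dimethylbutanoic acid, via hydroxy acid 7 (not isolated), via lactone 8 (not isolated)
Conditions: H2 (4 bar), Pd/C, AcOH, 50 °C
Reagents that add atoms: none
Why: Catalytic hydrogenolysis of an electron-rich aryl ketone to the methylene group over palladium, by way of the benzylic alcohol and its γ-lactone whose benzylic C–O bonds are cleaved in turn, is the classical reduction of 4-aryl-4-oxobutanoic acids, and the weakly acidic medium should not enolise the stereocentre beside the ketone.

Step 4
Reactants: 9 (2R,3R)-4-(3,4-dimethoxyphenyl)-2,3-dimethylbutanoic acid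
Product: 11 (2R,3R)-6,7-dimethoxy-2,3-dimethyl-3,4-dihydronaphthalen-1(2H)-one, via mixed anhydride 10 (not isolated)
Conditions: (CF3CO)2O, CF3CO2H, CH2Cl2, 0 °C to rt
Reagents that add atoms: none
Why: Trifluoroacetic anhydride turns acid 9 into mixed anhydride 10, which in trifluoroacetic acid ionises to the acylium ion; ring A attacks it through C8a, and loss of the proton from the arenium ion gives the aryl ketone. This is an intramolecular Friedel–Crafts acylation of the Haworth tetralone type, well known for 4-(3,4-dialkoxyphenyl)butanoic acids. The six-membered ring (C1, C2, C3, C4, C4a, C8a) closes by 6-exo attack of the arene carbon on the acyl carbon. No stereocentre is created: C3 is not enolisable and is kept, while C2, now next to the ketone, may epimerise without consequence because it becomes sp2 in step 5. The selectivity needed is between the two ring carbons ortho to the side chain: C8a is para to the C6 methoxy group and unhindered, whereas the other is flanked by the chain and a methoxy group, so the 6,7-dimethoxy pattern should result.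

Step 5
Reactants: 11 (2R,3R)-6,7-dimethoxy-2,3-dimethyl-3,4-dihydronaphthalen-1(2H)-one; 3 4-bromo-1,2-dimethoxybenzene
Product: 15 (2R)-4-(3,4-dimethoxyphenyl)-6,7-dimethoxy-2,3-dimethyl-1,2-dihydronaphthalene, via arylmagnesium bromide 12 (not isolated), via organocerium 13 (not isolated), via carbinol 14 (not isolated)
Conditions: 3, Mg turnings, I2 (cat.), THF, reflux; anhydrous CeCl3, THF, 0 °C; then 11, 0 °C to rt; aq. HCl; then TsOH·H2O (cat.), toluene, 80 °C
Reagents that add atoms: none
Why: The arylmagnesium bromide made from 3 is transmetalated to a weakly basic organocerium reagent that adds 1,2 to the hindered, enolisable α-methyl tetralone (Imamoto organocerium addition), and acid-catalysed E1 dehydration of the tertiary diaryl carbinol, which can lose only the C2 hydrogen, should give the C1=C2 alkene; the C1 and C2 centres are erased on purpose and C3 is untouched.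

Step 6
Reactants: 15 (2R)-4-(3,4-dimethoxyphenyl)-6,7-dimethoxy-2,3-dimethyl-1,2-dihydronaphthalene
Product: 16 (1S,2R,3R)-1-(3,4-dimethoxyphenyl)-6,7-dimethoxy-2,3-dimethyl-1,2,3,4-tetrahydronaphthalene
Conditions: H2 (4 bar), Pd(OH)2/C, EtOAc–EtOH, rt
Reagents that add atoms: none
Why: Heterogeneous catalytic hydrogenation delivers both hydrogens syn to the tetrasubstituted styrenic alkene from the face opposite to the C3 methyl group, which sits pseudoaxial to avoid allylic strain with the C2 methyl group, so C1–H and C2–H should end up trans to it and the aryl and both methyl groups cis, as in (1S,2R,3R).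

Compound list
1 | meso-2,3-dimethylsuccinic acid, (2R,3S)-2,3-dimethylbutanedioic acid | OC(=O)[C@@H](C)[C@@H](C)C(=O)O | starting material
2 | meso-2,3-dimethylsuccinic anhydride, (3R,4S)-3,4-dimethyloxolane-2,5-dione | C[C@@H]1[C@H](C)C(=O)OC1=O | intermediate
3 | 4-bromo-1,2-dimethoxybenzene | COc1ccc(Br)cc1OC | starting material
4 | (3,4-dimethoxyphenyl)lithium | COc1ccc([Li])cc1OC | intermediate
5 | (3,4-dimethoxyphenyl)zinc trifluoromethanesulfonate | COc1ccc([Zn]OS(=O)(=O)C(F)(F)F)cc1OC | intermediate
6 | (2R,3S)-4-(3,4-dimethoxyphenyl)-2,3-dimethyl-4-oxobutanoic acid | COc1ccc(C(=O)[C@@H](C)[C@@H](C)C(=O)O)cc1OC | intermediate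
7 | (2R,3S)-4-(3,4-dimethoxyphenyl)-4-hydroxy-2,3-dimethylbutanoic acid, both C4 epimers | COc1ccc(C(O)[C@@H](C)[C@@H](C)C(=O)O)cc1OC | intermediate
8 | (3R,4S)-5-(3,4-dimethoxyphenyl)-3,4-dimethyloxolan-2-one, both C5 epimers | COc1ccc(C2OC(=O)[C@H](C)[C@@H]2C)cc1OC | intermediate
9 | (2R,3R)-4-(3,4-dimethoxyphenyl)-2,3-dimethylbutanoic acid | COc1ccc(C[C@@H](C)[C@@H](C)C(=O)O)cc1OC | intermediate
10 | (2R,3R)-4-(3,4-dimethoxyphenyl)-2,3-dimethylbutanoic trifluoroacetic anhydride | COc1ccc(C[C@@H](C)[C@@H](C)C(=O)OC(=O)C(F)(F)F)cc1OC | intermediate
11 | (2R,3R)-6,7-dimethoxy-2,3-dimethyl-3,4-dihydronaphthalen-1(2H)-one, cis-dimethyl | COc1cc2C[C@@H](C)[C@@H](C)C(=O)c2cc1OC | intermediate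
12 | (3,4-dimethoxyphenyl)magnesium bromide | COc1ccc([Mg]Br)cc1OC | intermediate
13 | dichloro(3,4-dimethoxyphenyl)cerium | COc1ccc([Ce](Cl)Cl)cc1OC | intermediate
14 | (2R,3R)-1-(3,4-dimethoxyphenyl)-6,7-dimethoxy-2,3-dimethyl-1,2,3,4-tetrahydronaphthalen-1-ol, both C1 epimers | COc1ccc(C2(O)c3cc(OC)c(OC)cc3C[C@@H](C)[C@H]2C)cc1OC | intermediate
15 | (2R)-4-(3,4-dimethoxyphenyl)-6,7-dimethoxy-2,3-dimethyl-1,2-dihydronaphthalene (C1=C2 alkene and 3R in target numbering) | COc1ccc(C2=C(C)[C@H](C)Cc3cc(OC)c(OC)cc32)cc1OC | intermediate
16 | (1S,2R,3R)-1-(3,4-dimethoxyphenyl)-6,7-dimethoxy-2,3-dimethyl-1,2,3,4-tetrahydronaphthalene, all-cis | COc1ccc([C@H]2c3cc(OC)c(OC)cc3C[C@@H](C)[C@H]2C)cc1OC | target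

Total step count: 6. Longest linear sequence: 6 steps (1 → 2 → 6 → 9 → 11 → 15 → 16).

Steps most likely to fail

Step 2. The catalyst may discriminate poorly between the two enantiotopic acyl–oxygen bonds with this electron-rich arylzinc reagent, or transmetalation may be sluggish. The fallback sets out from 2 and comes back at 9. The anhydride is opened with benzyl alcohol under cinchona-alkaloid control (quinidine or quinine, whichever directs the alcohol to the carbonyl next to the (R)-configured carbon; toluene, −55 °C) to give (2S,3R)-4-(benzyloxy)-2,3-dimethyl-4-oxobutanoic acid F1. Oxalyl chloride with catalytic DMF converts the free acid into benzyl (2R,3S)-4-chloro-2,3-dimethyl-4-oxobutanoate F2. A Negishi acylation of arylzinc 5 with Pd(PPh3)4 in THF at 0 °C gives benzyl (2R,3S)-4-(3,4-dimethoxyphenyl)-2,3-dimethyl-4-oxobutanoate F3. Hydrogenation over Pd/C in AcOH then removes the benzyl ester and reduces the ketone to the methylene group in one operation, giving acid 9.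

Step 6. Facial selectivity may be poor, because a single allylic methyl group is the only element that differentiates the two faces of the alkene. The fallback sets out from 11 and comes back at 16, and it uses the C2 configuration fixed in step 2 instead of erasing it. The organocerium addition of step 5 is stopped at carbinol 14, which is isolated (this needs the cis configuration at C2 of 11 to be intact, to be checked by NMR). Ionic hydrogenation (Et3SiH, BF3·OEt2, CH2Cl2, −78 °C) then reduces the diaryl cation at C1, with hydride expected to enter anti to the pseudoaxial C2 methyl group, which places the aryl group cis to both methyl groups. New compounds: none F0.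

Step 5. The ketone may be deprotonated (enolised) instead of attacked, or conversion may be low because the carbonyl is hindered and deactivated by the para methoxy group. The fallback sets out from 11 and comes back at 15. Enolisation is turned to advantage: KN(SiMe3)2 and PhNTf2 in THF at −78 °C give (3R)-6,7-dimethoxy-2,3-dimethyl-3,4-dihydronaphthalen-1-yl trifluoromethanesulfonate F4. Suzuki–Miyaura coupling with (3,4-dimethoxyphenyl)boronic acid (Pd(PPh3)4, K2CO3, dioxane–H2O, 80 °C) then gives alkene 15.

Further compounds
F1 | step 2 | (2S,3R)-4-(benzyloxy)-2,3-dimethyl-4-oxobutanoic acid | OC(=O)[C@@H](C)[C@@H](C)C(=O)OCc1ccccc1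
F2 | step 2 | benzyl (2R,3S)-4-chloro-2,3-dimethyl-4-oxobutanoate | ClC(=O)[C@@H](C)[C@@H](C)C(=O)OCc1ccccc1
F3 | step 2 | benzyl (2R,3S)-4-(3,4-dimethoxyphenyl)-2,3-dimethyl-4-oxobutanoate | COc1ccc(C(=O)[C@@H](C)[C@@H](C)C(=O)OCc2ccccc2)cc1OC
F0 | step 6 | none | none
F4 | step 5 | (3R)-6,7-dimethoxy-2,3-dimethyl-3,4-dihydronaphthalen-1-yl trifluoromethanesulfonate | COc1cc2C[C@@H](C)C(C)=C(OS(=O)(=O)C(F)(F)F)c2cc1OC
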